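## Structural features

The target has a pentacyclic core: a central benzene (ring A, one free CH) is fused on one side to dihydrobenzofuran 1 and on the other to dihydrobenzofuran 2, and its last two adjacent carbons belong to a seven-membered carbocycle that is also fused to a 3,5-dihydroxybenzene (ring B). Labels used here: C6 is the ring CH2 on ring A; C7 is the CH that carries the 2,4-dihydroxyphenyl group and is bonded to ring B next to one of its oxygens; C8 is the CH shared by the seven-membered ring and dihydrobenzofuran 2; C9 is the O–CH(4-hydroxyphenyl) of dihydrobenzofuran 2; C10 and C11 are the CH(3,5-dihydroxyphenyl) and O–CH(4-hydroxyphenyl) of dihydrobenzofuran 1. All five stereocentres are benzylic and R (7R,8R,9R,10R,11R): C8/C9 and C10/C11 are vicinal trans pairs, C7 and C8 sit on neighbouring carbons of ring B with the C7 aryl group on the face of the seven-membered ring opposite to C9, and the C10/C11 pair is too remote to be controlled by the other three. Fragile features are the eight free phenols, the two benzylic aryl ether bonds O–C9 and O–C11 (they ionise under acid next to C8–H and C10–H), and the many electron-rich rings that would all answer an electrophile. The real difficulty is threefold: to tie ring A to ring B through both C8 and the C6–C7 unit with the ring B oxygens correctly placed, to fix C8 absolutely although it lies between two similar aryl rings, and to reach the fully substituted ring A carbon that carries C10 without electrophilic substitution. The key step exploits the fact that ring B gives two adjacent carbons to the seven-membered ring, the one bonded to C8 having an H neighbour and the one bonded to C7 an oxygen neighbour, while ring A already holds C8 and C6 on adjacent carbons. Cutting the two ring B bonds therefore leaves a 3,5-dioxygenated aryne and a ring A-fused five-membered β-keto ester in which C8 is the nucleophilic carbon and C7 the ketone.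

## Logic of the disconnections

37 ⇒ 36. The eight phenolic O–H groups are traced back to O–CH3. The free phenols would not survive the acidic, basic and organometallic steps, and every fragment can carry methyl ethers from the start. Nothing is gained in skeleton, but all bond constructions become chemistry of a neutral octamethyl ether. The forward cleavage must spare the O–C9 and O–C11 bonds or let them re-close in the same trans sense.

36 ⇒ 33 (through 35 and 34). The C10–C11 bond of dihydrobenzofuran 1 is cut. C11 then is the CH2 of a benzylic ether and C10 a carbene carbon, so the ring comes from an intramolecular C–H insertion that a chiral catalyst controls; this is needed because no existing stereocentre is near enough to bias C10/C11. One ring and two stereocentres disappear. The forward step must set C10 by catalyst control in a crowded position and then allow C11 to equilibrate to trans.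

33 ⇒ 29 + 30. The ring A–C10 bond is cut. The ring A carbon carries bromine, so it becomes an aryllithium and C10 arrives as a nitrile carbon, directly at the imine level needed for the hydrazone. A whole aryl group is removed. Halogen–lithium exchange must outrun deprotonation of the benzylic CH groups, and the hindered C=N must exchange with hydrazine.

29 ⇒ 27 + 28. The O–C11 bond is cut at a phenol. The ether that is formed is not a protecting group: all of its atoms stay in the target. The forward step only needs a selective O-alkylation.

27 ⇒ 25 + 26. The C7–aryl bond is cut. C7 is ortho and para to the ring B oxygens, so its cation forms by protonation of a C6=C7 alkene, and 26 is nucleophilic at the required carbon. A stereocentre and an aryl group are removed and an achiral alkene remains. The arene must enter on the face of C7 opposite to C9, which the closed dihydrobenzofuran 2 has to enforce.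

25 ⇒ 23 (through 24). The O–C9 bond is cut. A p-methoxybenzylic cation at C9 captured by the ring A phenol closes the ring trans under thermodynamic control, so only C8 has to be right in the precursor. One ring is removed. The forward step must not lose C8 through elimination.

23 ⇒ 22. The C9–H bond is cut to a ketone. In 22 the C8 centre is labile (α to the ketone, doubly benzylic), so one asymmetric reduction with dynamic kinetic resolution can deliver C8. Two stereocentres are removed. The catalyst must tell ring A from ring B at C8, and enolisation must be faster than reduction.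

22 ⇒ 19 + 20. The C9–aryl bond is cut to a carboxyl carbon at C8, the group that the key step leaves there. An aryl group is removed. The acylation must stop at the ketone, which the acidity of C8–H ensures.

19 ⇒ 16 (through 18 and 17). Functional group changes only: the C6=C7 alkene is traced back to the C7 ketone and the acid to the methyl ester. The ketone must be masked during the organometallic and hydride steps in an achiral form that is also the direct precursor of the C7 cation. The dehydration must leave the acetal protecting groups intact.

16 ⇒ 8 + 13. The ring B–C8 and ring B–C7 bonds are cut, giving back the C7–C8 bond of a five-membered ring. This removes ring B and the seven-membered ring in one operation and leads to two simple benzenoid fragments. The forward step needs the C8 carbon to attack the aryne carbon remote from the flanking methoxy group. Two spectator changes are built into 8: a bromine on the ring A carbon that will carry C10 (so that no electrophilic substitution is needed on a molecule with six electron-rich rings), and methoxymethyl ethers on the ring A oxygens (removable without hydrogenolysis, which neither the bromine nor the C6=C7 alkene would survive).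

8 ⇒ 4 (through 7 and 6). The ring A–C8 bond is cut to a rhodium carbenoid precursor, and the keto ester chain is traced back to an arylacetic acid. The bicycle becomes a monosubstituted chain on ring A. The carbenoid has only one free ortho carbon to attack, so no regiochemical question arises.

4 ⇒ 1 (through 3 and 2). The C–Br bond and the O-acetals are removed. The forward bromination must go ortho to the side chain and not between the two oxygens.

13 ⇒ 9 (through 12, 11 and 10). The C–Si and O–S bonds are traced back to an ortho-bromophenol and then to the phenol. The forward sequence relies on ortho bromination and a 1,3-silyl shift from oxygen to carbon.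

## Other disconnections considered

Alternative 1: The cut removes ring A as such: the two ring A C–C bonds that join the oxygen-bearing carbon of dihydrobenzofuran 2 to the carbon bearing C8, and the carbon bearing C6 to the carbon bearing C10, plus the O–aryl bond of dihydrobenzofuran 1. In the forward sense, heating triyne A1 would let its alkoxy-1,3-diyne and the alkyne tethered through O–C9–C8 undergo a hexadehydro-Diels–Alder cycloaromatisation to a ring A aryne already fused to dihydrobenzofuran 2. The C11 carbinol would then add O–H across the aryne to give benzodifuran A2. In its favour: ring A is made with all six substituents placed by connectivity, both heterocycles close in one operation, and C8–C11 can be set in an open chain by standard asymmetric methods. Against it here: A1 is a 1-alkoxy-1,3-diyne whose O-alkyl group has a β-hydrogen (H8), a type of ynol ether that tends to fragment to a ketene and an alkene at the temperatures of the cycloaromatisation. C8 and C10 would be propargylic and benzylic and therefore easy to epimerise. After A2 the seven-membered ring would still have to be closed by a Friedel–Crafts alkylation from a C7 cation. Compared with the chosen plan, the alternative is the better on convergence and on ring A substitution (no halogen handle, no catalyst-controlled closure of dihydrobenzofuran 1). It is the equal on C7 (a cation captured by an arene in both, there as a ring closure with the facial bias of C8 less well defined). It is weaker on mechanism (thermal chemistry of a labile polyyne against a fluoride-triggered insertion of two stable partners) and probably on step economy, since A1 with five stereocentres is unlikely to be reached in fewer steps than 16.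

Alternative 2: The cut removes four bonds of ring B and keeps a cycloheptene fused to ring A. In the forward sense, irradiation of diazomethyl ketone A3 would trigger a Wolff rearrangement to a vinylketene. This would add (2+2) to siloxyalkyne A4, and four-electron ring opening followed by six-electron closure would give A5, with ring B formed as a monosilylated resorcinol. In its favour: cycloalkenyl diazomethyl ketones are the classical substrates of this benzannulation, the meta-dioxygenation and its position follow from the mechanism, and the conditions are neutral. C7 and C8 would be set before ring B exists, so no C7 cation is needed; on this point the alternative is the better. Against it here: A3 is a ring A-fused cycloheptene with three stereocentres and a dihydrobenzofuran, far harder to make than 8. C7–H would be γ to the enone carbonyl and benzylic, so it could epimerise through dienol or ketene intermediates. The photochemical step has to work among several electron-rich chromophores. A5 still has an unsubstituted ring A carbon where C10 must be attached, so the late electrophilic substitution problem returns. Compared with the chosen plan, regiocontrol of ring B is equal (by mechanism there, by the methoxy group of the aryne here). Step economy is poorer, because four bonds are made in the key step but the seven-membered ring must be built separately beforehand, whereas the aryne insertion makes that ring and both ring B bonds from two benzene derivatives.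

Alternative 3: The cut is the ring A–C8 bond of dihydrobenzofuran 2, traced back to a six-membered pyranone. In the forward sense, PhI(OAc)2 with HC(OMe)3 and H2SO4 would convert flavanone A6 into its enol ether and iodinate C3. Ring A would then migrate from the carbonyl carbon to C3, contracting the ring to the trans ester A7. In its favour: the reaction type is established for flavanones and uses cheap reagents. C9 is inherited from C2 of A6 and C8 follows as the trans partner, so the absolute configuration of both centres comes from one simple stereocentre; on this point the alternative is the better, since the chosen plan depends on a dynamic kinetic resolution. Against it here: only one skeletal bond and the smallest ring are made. The carbon attached to C8 in A7 is an ester carbon, so ring B would have to be grown from it or brought in by a decarboxylative arylation that would erase the C8 configuration just set. The ring A methyl group would need benzylic functionalisation to carry C6–C7. C8–H in A7 is α to the ester and β to the aryloxy group, which invites ring opening by elimination. A6 can racemise through its chalcone under acid. Compared with the chosen plan, robustness of the key step is equal, but the gain in skeleton is much smaller, and the seven-membered ring, ring B and C7 would cost more steps afterwards than the whole chosen sequence from 16.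

Key step: step 8

Remark on the key-step structures: mapping 8 and 16 atom by atom onto the target confirms both skeletons (ring A oxygens ortho and para to C8; ring B methoxy group next to the carbon that bears C7). Nothing is changed in them except the spectator groups named above.

Assumption on catalyst sense: the sense of induction of RuCl[(R,R)-TsDPEN](mesitylene) in step 13 and of Rh2(R-PTAD)4 in step 18 is assigned by analogy with simple aryl ketones and simple benzyl aryl ethers. Both catalysts exist as either enantiomer, and the antipode would be used if induction at C8 or C10 ran the other way.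

Remark on names: tricyclic intermediates use the locants of 5H-dibenzo[a,d]cycloheptene (position 5 = C8, position 10 = C7, position 11 = C6). Stereodescriptors are always given with the labels C7 to C11.

## Route

Step 1
Reactants: 1 3,5-dihydroxyphenylacetic acid
Product: 3 2-[3,5-bis(methoxymethoxy)phenyl]acetic acid, via methoxymethyl ester 2 (not isolated)
Conditions: MOMCl, iPr2NEt, CH2Cl2, 0 °C → rt; then LiOH, THF/H2O, rt; dil. HCl to pH 4 at 0 °C
Reagents that add atoms: chloromethyl methyl ether, COCCl; lithium hydroxide, [Li+].[OH-]
Why: MOMCl alkylates both phenols and the carboxylate under amine base, and hydroxide then cleaves only the acyloxymethyl ester (acetal protection followed by saponification). MOM ethers are chosen because they survive fluoride, hydride, organomagnesium and rhodium carbenoid steps and can be removed without hydrogenolysis.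

Step 2
Reactants: 3 2-[3,5-bis(methoxymethoxy)phenyl]acetic acid
Product: 4 2-[2-bromo-3,5-bis(methoxymethoxy)phenyl]acetic acid
Conditions: NBS, MeCN, 0 °C
Reagents that add atoms: N-bromosuccinimide, O=C1CCC(=O)N1Br
Why: Electrophilic aromatic bromination goes to the position ortho to the side chain, which is para to one and ortho to the other MOM ether and less hindered than the carbon between the two ethers. The bromine is the later handle for the ring A–C10 bond and leaves only one ortho position free for the ring closure of step 5.

Step 3
Reactants: 4 2-[2-bromo-3,5-bis(methoxymethoxy)phenyl]acetic acid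
Product: 6 methyl 4-[2-bromo-3,5-bis(methoxymethoxy)phenyl]-3-oxobutanoate, via acyl imidazolide 5 (not isolated)
Conditions: CDI, THF, rt; then KO2CCH2CO2Me, MgCl2, Et3N, MeCN/THF, rt → 40 °C
Reagents that add atoms: potassium methyl malonate, COC(=O)CC(=O)[O-].[K+]
Why: The acyl imidazolide acylates the magnesium enolate of the malonate half-ester and loss of CO2 gives the β-keto ester (malonate half-ester acylation–decarboxylation).

Step 4
Reactants: 6 methyl 4-[2-bromo-3,5-bis(methoxymethoxy)phenyl]-3-oxobutanoate
Product: 7 methyl 4-[2-bromo-3,5-bis(methoxymethoxy)phenyl]-2-diazo-3-oxobutanoate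
Conditions: 4-AcNHC6H4SO2N3, Et3N, MeCN, 0 °C → rt
Reagents that add atoms: 4-acetamidobenzenesulfonyl azide, CC(=O)Nc1ccc(cc1)S(=O)(=O)N=[N+]=[N-]
Why: Regitz diazo transfer to the active methylene group; the benzylic CH2 is far less acidic and is left alone.

Step 5
Reactants: 7 methyl 4-[2-bromo-3,5-bis(methoxymethoxy)phenyl]-2-diazo-3-oxobutanoate
Product: 8 methyl 4-bromo-5,7-bis(methoxymethoxy)-2-oxo-2,3-dihydro-1H-indene-1-carboxylate
Conditions: Rh2(OAc)4 (1 mol%), CH2Cl2, rt, slow addition
Reagents that add atoms: none
Why: The rhodium carbenoid attacks the only free ortho carbon of the ring, which is activated by an ortho and a para MOM ether, and rearomatisation closes the five-membered ring (formal aromatic C–H insertion of an α-diazo-β-keto ester to a 2-indanone-1-carboxylate). C1 of 8 is enolisable and carries no configuration.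

Step 6
Reactants: 9 3,5-dimethoxyphenol
Product: 10 2-bromo-3,5-dimethoxyphenol
Conditions: NBS, CH2Cl2, −78 °C → 0 °C
Reagents that add atoms: N-bromosuccinimide, O=C1CCC(=O)N1Br
Why: Bromination of the phenol with NBS at low temperature in a non-polar solvent is directed ortho to the hydroxyl group; the carbon between OH and OMe is less hindered than the one between the two methoxy groups.

Step 7
Reactants: 10 2-bromo-3,5-dimethoxyphenol
Product: 13 3,5-dimethoxy-2-(trimethylsilyl)phenyl trifluoromethanesulfonate, via trimethylsilyl ether 11 (not isolated), via lithium phenoxide 12 (not isolated)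
Conditions: (Me3Si)2NH, THF, 65 °C; evaporate; n-BuLi, THF, −100 °C → −80 °C; Tf2O, −100 °C → rt
Reagents that add atoms: hexamethyldisilazane, C[Si](C)(C)N[Si](C)(C)C; trifluoromethanesulfonic anhydride, O=S(=O)(OS(=O)(=O)C(F)(F)F)C(F)(F)F
Why: O-Silylation, bromine–lithium exchange and 1,3-migration of silicon from oxygen to carbon (retro-Brook rearrangement) give the ortho-silyl phenoxide, which is triflated in the same flask (the standard route to ortho-silylaryl triflates).

Step 8
Reactants: 8 methyl 4-bromo-5,7-bis(methoxymethoxy)-2-oxo-2,3-dihydro-1H-indene-1-carboxylate; 13 3,5-dimethoxy-2-(trimethylsilyl)phenyl trifluoromethanesulfonate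
Product: 16 methyl 1-bromo-7,9-dimethoxy-2,4-bis(methoxymethoxy)-10-oxo-10,11-dihydro-5H-dibenzo[a,d]cycloheptene-5-carboxylate, via 3,5-dimethoxybenzyne 14 (not isolated), via cesium benzocyclobutenoxide 15 (not isolated)
Conditions: CsF (2.5 equiv), MeCN, 80 °C
Reagents that add atoms: none
Why: CsF unmasks aryne 14 from 13 and, acting as base, forms the cesium enolate of 8 at C1 (the future C8), the most acidic site of the substrate. The enolate carbon adds to the aryne carbon remote from the flanking methoxy group, because the negative charge then develops on the carbon next to that inductively withdrawing oxygen and the approach avoids the ortho substituent; this places C8 on the ring B carbon with an H neighbour and the aryl anion on the carbon next to OMe. The aryl anion closes onto the C2 ketone (the future C7) in a 4-exo-trig addition to give benzocyclobutenoxide 15, and retro-aldol-type cleavage of the old C1–C2 bond, driven by release of four-ring strain and formation of the doubly benzylic ester enolate, opens it. The seven-membered ring is thus closed by two-carbon expansion of the five-membered ring (four-ring closure, then fragmentation) and not by a direct seven-membered cyclisation, and the skeletal bonds ring B–C8 and ring B–C7 are formed. The closest known reaction type is the fluoride-induced acyl-alkylation of arynes by β-keto esters, including ring expansion of cyclic β-keto esters. No lasting stereocentre is formed: C8 stays α to the ester and doubly benzylic and is carried as a racemic, labile centre. The selectivities needed are C- over O-arylation and ring expansion over simple α-arylation; the soft, fully substituted enolate carbon and the ketone held four atoms from the aryl anion should secure both, and the aryl bromide and the MOM ethers are inert to CsF.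

Step 9
Reactants: 16 methyl 1-bromo-7,9-dimethoxy-2,4-bis(methoxymethoxy)-10-oxo-10,11-dihydro-5H-dibenzo[a,d]cycloheptene-5-carboxylate
Product: 17 methyl 1-bromo-10-hydroxy-7,9-dimethoxy-2,4-bis(methoxymethoxy)-10,11-dihydro-5H-dibenzo[a,d]cycloheptene-5-carboxylate (mixture of diastereomers)
Conditions: NaBH4, MeOH/THF, 0 °C
Reagents that add atoms: none
Why: NaBH4 reduces the aryl ketone and leaves the methyl ester, the aryl bromide and the acetals (chemoselective borohydride reduction). The diastereomer mixture is of no consequence because C7 becomes sp2 in step 10.

Step 10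
Reactants: 17 methyl 1-bromo-10-hydroxy-7,9-dimethoxy-2,4-bis(methoxymethoxy)-10,11-dihydro-5H-dibenzo[a,d]cycloheptene-5-carboxylate
Product: 18 methyl 1-bromo-7,9-dimethoxy-2,4-bis(methoxymethoxy)-5H-dibenzo[a,d]cycloheptene-5-carboxylate
Conditions: camphorsulfonic acid (10 mol%), 4 Å MS, toluene, 40 °C
Reagents that add atoms: none
Why: The 2,4-dimethoxybenzylic alcohol ionises under mild sulfonic acid catalysis and the cation loses a C6 proton, its only β-hydrogen (E1 dehydration); the sieves take up the water so that the MOM ethers are not hydrolysed. The achiral C6=C7 alkene masks C7 through the organometallic and hydride steps and is the direct precursor of the C7 cation needed in step 15.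

Step 11
Reactants: 18 methyl 1-bromo-7,9-dimethoxy-2,4-bis(methoxymethoxy)-5H-dibenzo[a,d]cycloheptene-5-carboxylate
Product: 19 1-bromo-7,9-dimethoxy-2,4-bis(methoxymethoxy)-5H-dibenzo[a,d]cycloheptene-5-carboxylic acid
Conditions: LiOH, THF/MeOH/H2O, 50 °C; dil. HCl to pH 4 at 0 °C
Reagents that add atoms: lithium hydroxide, [Li+].[OH-]
Why: Saponification of the methyl ester; the aryl bromide, the alkene and the MOM ethers are stable to hydroxide, and C8 is still labile, so no stereochemical question arises.

Step 12
Reactants: 19 1-bromo-7,9-dimethoxy-2,4-bis(methoxymethoxy)-5H-dibenzo[a,d]cycloheptene-5-carboxylic acid; 20 4-methoxyphenylmagnesium bromide (THF solution)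
Product: 22 [1-bromo-7,9-dimethoxy-2,4-bis(methoxymethoxy)-5H-dibenzo[a,d]cyclohepten-5-yl](4-methoxyphenyl)methanone, via acyl imidazolide 21 (not isolated)
Conditions: CDI, THF, rt; then 20 (3.5 equiv), −78 °C → 0 °C; aq. NH4Cl
Reagents that add atoms: none
Why: The acyl imidazolide reacts with the aryl Grignard reagent either by direct addition or, after deprotonation at C8, through the diaryl ketene; both paths end at the magnesium enolate of 22, which cannot take up a second equivalent (ketone synthesis from an acyl imidazolide). Excess reagent is needed because imidazole and the acidic C8–H each consume one equivalent.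

Step 13
Reactants: 22 [1-bromo-7,9-dimethoxy-2,4-bis(methoxymethoxy)-5H-dibenzo[a,d]cyclohepten-5-yl](4-methoxyphenyl)methanone
Product: 23 (9R)-[(8R)-1-bromo-7,9-dimethoxy-2,4-bis(methoxymethoxy)-5H-dibenzo[a,d]cyclohepten-5-yl](4-methoxyphenyl)methanol
Conditions: RuCl[(R,R)-TsDPEN](mesitylene) (2 mol%), HCO2H/Et3N (5:2 azeotrope), DMF, 40 °C
Reagents that add atoms: none
Why: Asymmetric transfer hydrogenation with dynamic kinetic resolution of an α-aryl ketone: C8 racemises through the enol in the basic medium faster than either enantiomer is reduced. The (R,R)-catalyst delivers hydride to one face of the aryl ketone (C9 R, as with simple aryl ketones) and, by the Felkin–Anh preference with the ortho-oxygenated ring A as the large group, should select the (8R)-ketone to give (8R,9R)-23. C9 is re-formed in step 14, so only the C8 configuration has to be delivered here.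

Step 14
Reactants: 23 (9R)-[(8R)-1-bromo-7,9-dimethoxy-2,4-bis(methoxymethoxy)-5H-dibenzo[a,d]cyclohepten-5-yl](4-methoxyphenyl)methanol
Product: 25 (8R,9R)-tetracyclic bromophenol (5H-dibenzo[a,d]cycloheptene with C6=C7 intact; the position 4 oxygen and C8 bridged by C9H(4-methoxyphenyl) into a trans-2,3-dihydrobenzofuran; OH at position 2; Br at position 1; OMe at positions 7 and 9), via diphenol carbinol 24 (not isolated)
Conditions: HCl (from AcCl), MeOH/THF, 0 °C → rt; evaporate; TsOH·H2O (cat.), CH2Cl2, 4 Å MS, rt
Reagents that add atoms: none
Why: Acidic methanol removes both MOM acetals; the p-methoxybenzylic C9 carbinol (or its methyl ether) then ionises and the neighbouring ring A phenol captures the cation in a reversible 5-exo closure, so the thermodynamically preferred trans ring (C9 R, aryl anti to ring B at C8) results once methanol is removed (acetal cleavage and SN1 etherification). C8 is not touched; the same ionisation and phenol capture closes pterocarpans from isoflavan-4-ols without loss of the adjacent centre, and the tub-shaped C6=C7 stilbene is a far weaker base than the carbinol.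

Step 15
Reactants: 25 (8R,9R)-tetracyclic bromophenol; 26 1,3-dimethoxybenzene
Product: 27 (7R,8R,9R)-7-(2,4-dimethoxyphenyl) tetracyclic bromophenol (as 25 but C6 is CH2 and C7 is CH bearing the 2,4-dimethoxyphenyl group)
Conditions: 26 (10 equiv), TsOH·H2O (0.2 equiv), (CF3)2CHOH/CH2Cl2, 0 °C → rt
Reagents that add atoms: none
Why: Protonation at C6 gives the C7 cation stabilised by the ortho and para methoxy groups of ring B, and 26 attacks through its C4 (para to one OMe, ortho to the other) in a Friedel–Crafts hydroarylation. The closed dihydrobenzofuran holds C9 pseudo-equatorial, so H8 is pseudo-axial on the convex face of the folded tricycle and the arene should enter C7 on that open face, cis to H8 and trans to C9 (7R). This isomer also keeps the C7–H bond in the plane of ring B next to its methoxy group, so kinetic and thermodynamic preferences agree.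

Step 16
Reactants: 27 (7R,8R,9R)-7-(2,4-dimethoxyphenyl) tetracyclic bromophenol; 28 4-methoxybenzyl chloride
Product: 29 (7R,8R,9R)-4-methoxybenzyl ether of 27
Conditions: K2CO3, n-Bu4NI (cat.), DMF, 40 °C
Reagents that add atoms: none
Why: Williamson etherification of the ring A phenoxide with the benzylic chloride. The CH2 of this ether is the future C11 and its aryl group the 4-oxygenated ring of dihydrobenzofuran 1, so no atom of it is lost later.

Step 17
Reactants: 29 (7R,8R,9R)-4-methoxybenzyl ether of 27; 30 3,5-dimethoxybenzonitrile
Product: 33 (7R,8R,9R)-diaryl ketone hydrazone (as 29 but Br replaced by C(=N–NH2)(3,5-dimethoxyphenyl)), via aryllithium 31 (not isolated), via lithium ketimide 32 (not isolated)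
Conditions: n-BuLi, THF, −78 °C; 30, −78 °C → 0 °C; then N2H4·H2O, AcOH, EtOH, 70 °C
Reagents that add atoms: hydrazine hydrate, NN.O
Why: Bromine–lithium exchange at −78 °C is faster than any deprotonation, the aryllithium adds once to the nitrile, and the N–H ketimine set free by acetic acid exchanges with hydrazine (transimination), which avoids condensation on a di-ortho-substituted diaryl ketone. The hydrazone geometry is irrelevant because both isomers give the same diazo compound.

Step 18
Reactants: 33 (7R,8R,9R)-diaryl ketone hydrazone
Product: 36 (7R,8R,9R,10R,11R)-octamethyl ether of the target, via diazo compound 34 (not isolated), via cis-dihydrobenzofuran 35 (not isolated)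
Conditions: MnO2, CH2Cl2, rt; filter; Rh2(R-PTAD)4 (1 mol%), CH2Cl2, 0 °C → rt; then CF3CO2H, 0 °C → rt
Reagents that add atoms: none
Why: MnO2 oxidises the hydrazone to the diaryldiazomethane, and the chiral rhodium carbene inserts into the electron-rich benzylic C–H bond of the 4-methoxybenzyl ether five atoms away (intramolecular C–H insertion of a donor/donor carbene), closing dihydrobenzofuran 1 as the cis isomer with C10 set by the catalyst (10R). CF3CO2H then ionises the O–C11 bond reversibly to the p-methoxybenzylic cation and the ring re-closes trans (11R) without touching C10.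

Step 19
Reactants: 36 (7R,8R,9R,10R,11R)-octamethyl ether of the target
Product: 37 CNP0154047.1, the (7R,8R,9R,10R,11R)-octaphenol
Conditions: BBr3 (20 equiv), CH2Cl2, −78 °C → rt; MeOH, then H2O
Reagents that add atoms: none
Why: BBr3 cleaves all eight aryl methyl ethers by O-complexation and bromide attack at methyl (Lewis acid demethylation). No alkene or other group competes, and any transient opening of the two benzylic aryl ether bonds can only re-close to the trans rings already in place.

## Compound list

1 | 3,5-dihydroxyphenylacetic acid | O=C(O)Cc1cc(O)cc(O)c1 | starting material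
2 | methoxymethyl 2-[3,5-bis(methoxymethoxy)phenyl]acetate | COCOC(=O)Cc1cc(OCOC)cc(OCOC)c1 | intermediate (not isolated)
3 | 2-[3,5-bis(methoxymethoxy)phenyl]acetic acid | OC(=O)Cc1cc(OCOC)cc(OCOC)c1 | intermediate
4 | 2-[2-bromo-3,5-bis(methoxymethoxy)phenyl]acetic acid | OC(=O)Cc1cc(OCOC)cc(OCOC)c1Br | intermediate
5 | 2-[2-bromo-3,5-bis(methoxymethoxy)phenyl]-1-(imidazol-1-yl)ethanone | O=C(Cc1cc(OCOC)cc(OCOC)c1Br)n1ccnc1 | intermediate (not isolated)
6 | methyl 4-[2-bromo-3,5-bis(methoxymethoxy)phenyl]-3-oxobutanoate | COC(=O)CC(=O)Cc1cc(OCOC)cc(OCOC)c1Br | intermediate
7 | methyl 4-[2-bromo-3,5-bis(methoxymethoxy)phenyl]-2-diazo-3-oxobutanoate | COC(=O)C(=[N+]=[N-])C(=O)Cc1cc(OCOC)cc(OCOC)c1Br | intermediate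
8 | methyl 4-bromo-5,7-bis(methoxymethoxy)-2-oxo-2,3-dihydro-1H-indene-1-carboxylate | COC(=O)C1C(=O)Cc2c(Br)c(OCOC)cc(OCOC)c21 | intermediate (key-step precursor)
9 | 3,5-dimethoxyphenol | COc1cc(O)cc(OC)c1 | starting material
10 | 2-bromo-3,5-dimethoxyphenol | COc1cc(O)c(Br)c(OC)c1 | intermediate
11 | (2-bromo-3,5-dimethoxyphenoxy)trimethylsilane | COc1cc(O[Si](C)(C)C)c(Br)c(OC)c1 | intermediate (not isolated)
12 | lithium 3,5-dimethoxy-2-(trimethylsilyl)phenoxide | COc1cc([O-])c([Si](C)(C)C)c(OC)c1.[Li+] | intermediate (not isolated)
13 | 3,5-dimethoxy-2-(trimethylsilyl)phenyl trifluoromethanesulfonate | COc1cc(OC)c([Si](C)(C)C)c(OS(=O)(=O)C(F)(F)F)c1 | intermediate (key-step precursor)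
14 | 3,5-dimethoxybenzyne | COC1=CC(OC)=CC#C1 | intermediate (not isolated)
15 | cesium benzocyclobutenoxide (C8 quaternary, bonded to ester, ring A, ring B and C7; C7 bears O−) | COC(=O)C12c3cc(OC)cc(OC)c3C1([O-])Cc1c(Br)c(OCOC)cc(OCOC)c21.[Cs+] | intermediate (not isolated)
16 | methyl 1-bromo-7,9-dimethoxy-2,4-bis(methoxymethoxy)-10-oxo-10,11-dihydro-5H-dibenzo[a,d]cycloheptene-5-carboxylate | COC(=O)C1c2cc(OC)cc(OC)c2C(=O)Cc2c(Br)c(OCOC)cc(OCOC)c21 | intermediate (key-step product)
17 | methyl 1-bromo-10-hydroxy-7,9-dimethoxy-2,4-bis(methoxymethoxy)-10,11-dihydro-5H-dibenzo[a,d]cycloheptene-5-carboxylate | COC(=O)C1c2cc(OC)cc(OC)c2C(O)Cc2c(Br)c(OCOC)cc(OCOC)c21 | intermediate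
18 | methyl 1-bromo-7,9-dimethoxy-2,4-bis(methoxymethoxy)-5H-dibenzo[a,d]cycloheptene-5-carboxylate | COC(=O)C1c2cc(OC)cc(OC)c2C=Cc2c(Br)c(OCOC)cc(OCOC)c21 | intermediate
19 | 1-bromo-7,9-dimethoxy-2,4-bis(methoxymethoxy)-5H-dibenzo[a,d]cycloheptene-5-carboxylic acid | OC(=O)C1c2cc(OC)cc(OC)c2C=Cc2c(Br)c(OCOC)cc(OCOC)c21 | intermediate
20 | 4-methoxyphenylmagnesium bromide | COc1ccc([Mg]Br)cc1 | starting material (commercial THF solution; also from 4-bromoanisole and Mg)
21 | [1-bromo-7,9-dimethoxy-2,4-bis(methoxymethoxy)-5H-dibenzo[a,d]cyclohepten-5-yl](imidazol-1-yl)methanone | O=C(C1c2cc(OC)cc(OC)c2C=Cc2c(Br)c(OCOC)cc(OCOC)c21)n1ccnc1 | intermediate (not isolated)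
22 | [1-bromo-7,9-dimethoxy-2,4-bis(methoxymethoxy)-5H-dibenzo[a,d]cyclohepten-5-yl](4-methoxyphenyl)methanone | COc1ccc(cc1)C(=O)C1c2cc(OC)cc(OC)c2C=Cc2c(Br)c(OCOC)cc(OCOC)c21 | intermediate
23 | (9R)-[(8R)-1-bromo-7,9-dimethoxy-2,4-bis(methoxymethoxy)-5H-dibenzo[a,d]cyclohepten-5-yl](4-methoxyphenyl)methanol | COCOc1cc(OCOC)c2c(c1Br)C=Cc1c(OC)cc(OC)cc1[C@H]2[C@@H](O)c1ccc(OC)cc1 | intermediate
24 | (9R)-[(8R)-1-bromo-2,4-dihydroxy-7,9-dimethoxy-5H-dibenzo[a,d]cyclohepten-5-yl](4-methoxyphenyl)methanol | Oc1cc(O)c2c(c1Br)C=Cc1c(OC)cc(OC)cc1[C@H]2[C@@H](O)c1ccc(OC)cc1 | intermediate (not isolated)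
25 | (8R,9R)-tetracyclic bromophenol with closed trans-dihydrobenzofuran 2 and C6=C7 double bond | Oc1cc2c3c(c1Br)C=Cc1c(OC)cc(OC)cc1[C@H]3[C@H](c1ccc(OC)cc1)O2 | intermediate
26 | 1,3-dimethoxybenzene | COc1cccc(OC)c1 | starting material
27 | (7R,8R,9R)-7-(2,4-dimethoxyphenyl) tetracyclic bromophenol | Oc1cc2c3c(c1Br)C[C@H](c1ccc(OC)cc1OC)c1c(OC)cc(OC)cc1[C@H]3[C@H](c1ccc(OC)cc1)O2 | intermediate
28 | 4-methoxybenzyl chloride | COc1ccc(CCl)cc1 | starting material
29 | (7R,8R,9R)-4-methoxybenzyl ether of 27 | COc1ccc(COc2cc3c4c(c2Br)C[C@H](c2ccc(OC)cc2OC)c2c(OC)cc(OC)cc2[C@H]4[C@H](c2ccc(OC)cc2)O3)cc1 | intermediate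
30 | 3,5-dimethoxybenzonitrile | COc1cc(C#N)cc(OC)c1 | starting material
31 | (7R,8R,9R)-aryllithium from 29 (Li in place of Br) | COc1ccc(COc2cc3c4c(c2[Li])C[C@H](c2ccc(OC)cc2OC)c2c(OC)cc(OC)cc2[C@H]4[C@H](c2ccc(OC)cc2)O3)cc1 | intermediate (not isolated)
32 | (7R,8R,9R)-N-lithio diaryl ketimine | COc1ccc(COc2cc3c4c(c2C(=N[Li])c2cc(OC)cc(OC)c2)C[C@H](c2ccc(OC)cc2OC)c2c(OC)cc(OC)cc2[C@H]4[C@H](c2ccc(OC)cc2)O3)cc1 | intermediate (not isolated)
33 | (7R,8R,9R)-diaryl ketone hydrazone | COc1ccc(COc2cc3c4c(c2C(=NN)c2cc(OC)cc(OC)c2)C[C@H](c2ccc(OC)cc2OC)c2c(OC)cc(OC)cc2[C@H]4[C@H](c2ccc(OC)cc2)O3)cc1 | intermediate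
34 | (7R,8R,9R)-diaryldiazomethane | COc1ccc(COc2cc3c4c(c2C(=[N+]=[N-])c2cc(OC)cc(OC)c2)C[C@H](c2ccc(OC)cc2OC)c2c(OC)cc(OC)cc2[C@H]4[C@H](c2ccc(OC)cc2)O3)cc1 | intermediate (not isolated)
35 | (7R,8R,9R,10R,11S)-octamethyl ether with cis-dihydrobenzofuran 1 | COc1ccc([C@H]2Oc3cc4c5c(c3[C@H]2c2cc(OC)cc(OC)c2)C[C@H](c2ccc(OC)cc2OC)c2c(OC)cc(OC)cc2[C@H]5[C@H](c2ccc(OC)cc2)O4)cc1 | intermediate (not isolated)
36 | (7R,8R,9R,10R,11R)-octamethyl ether of the target | COc1ccc([C@@H]2Oc3cc4c5c(c3[C@H]2c2cc(OC)cc(OC)c2)C[C@H](c2ccc(OC)cc2OC)c2c(OC)cc(OC)cc2[C@H]5[C@H](c2ccc(OC)cc2)O4)cc1 | intermediate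
37 | CNP0154047.1 | Oc1ccc([C@@H]2Oc3cc4c5c(c3[C@H]2c2cc(O)cc(O)c2)C[C@H](c2ccc(O)cc2O)c2c(O)cc(O)cc2[C@H]5[C@H](c2ccc(O)cc2)O4)cc1 | target

## Step count and least certain steps

Total step count: 19. Longest linear sequence: 17 steps (steps 1–5 and 8–19); steps 6–7 are a two-step branch to 13.

**Step 8 (key step).** The aryl anion formed after C-arylation may partition between closure onto the ketone and protonation, giving simple α-arylation without ring expansion. O-arylation of the largely enolic, fully substituted C1 position may compete, and attack at the wrong aryne carbon may leak in because the nucleophile is bulky.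

The fallback sets out from 8 and returns at 16, and forms the same two bonds one after the other. Arylation of 8 at C1 with (3,5-dimethoxyphenyl)lead triacetate, ArPb(OAc)3, in CHCl3/pyridine would give the quaternary keto ester methyl 4-bromo-1-(3,5-dimethoxyphenyl)-5,7-bis(methoxymethoxy)-2-oxo-2,3-dihydro-1H-indene-1-carboxylate F1. NaOMe in MeOH would open it by retro-Claisen cleavage of the C1–C2 bond to the diester methyl 2-{2-bromo-6-[1-(3,5-dimethoxyphenyl)-2-methoxy-2-oxoethyl]-3,5-bis(methoxymethoxy)phenyl}acetate F2. One equivalent of LiOH would hydrolyse the unhindered arylacetate ester to the monoacid 2-{2-bromo-6-[1-(3,5-dimethoxyphenyl)-2-methoxy-2-oxoethyl]-3,5-bis(methoxymethoxy)phenyl}acetic acid F3. Its mixed anhydride with (CF3CO)2O in CH2Cl2 buffered by 2,6-di-tert-butylpyridine would acylate the 3,5-dimethoxyphenyl ring at an ortho position (both are equivalent) in an intramolecular Friedel–Crafts reaction, closing the seven-membered ring to 16. No aryne and no regiochemical choice is involved.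

**Step 13.** Discrimination between the two aryl rings that flank C8 may be weak, so that both C8 configurations are reduced at similar rates. Enolisation on the tub-shaped tricycle may also be slower than reduction of the ketone, which would turn the dynamic resolution into a simple kinetic one.

The fallback sets out from 22 and returns at 23, replacing asymmetric catalysis by resolution with recycling. NaBH4/CeCl3 in MeOH/THF at −40 °C would reduce 22 without asymmetric induction; the Felkin–Anh preference should give the like pair, that is racemic 23. Preparative chromatography on a chiral stationary phase would separate 23 from its enantiomer, the (8S,9S)-carbinol F4. Oxidation of F4 with Dess–Martin periodinane would return it to 22, in which C8 is labile again, for another pass.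

**Step 15.** Facial selectivity at the C7 cation may be insufficient. The acid needed to protonate the twisted stilbene may also reversibly open the O–C9 bond, so that the excess arene captures the C9 cation, or ring A of a second molecule captures C7.

The fallback sets out from 25 and returns at 27, changing the cation precursor so that ionisation can be done at low temperature. TsOH in MeOH at 40 °C would add methanol across C6=C7 in the Markovnikov sense to give the C7 methyl ether F5 (both C7 epimers). BF3·OEt2 with 26 in CH2Cl2 at −78 °C would then ionise only this 2,4-dimethoxybenzylic ether, far below the temperature at which the aryl ether at C9 opens, and the kinetically controlled arylation should give 27.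

**Step 18.** The carbene carbon is flanked by two ortho substituents, so insertion may be slow and the chiral catalyst may not control C10 well. Insertion into the C7–H bond (also five atoms away) may compete, and the hindered C=N exchange of step 17 may already limit supply.

The fallback sets out from 27 and returns at 36, replacing steps 16–18 and repeating for dihydrobenzofuran 1 the logic used for dihydrobenzofuran 2. MOMCl/iPr2NEt would give the methoxymethyl ether F6. Pd(OAc)2/XPhos/NaOt-Bu in toluene would couple F6 with the enolate of the deoxybenzoin 2-(3,5-dimethoxyphenyl)-1-(4-methoxyphenyl)ethanone F7 (one step from anisole and 3,5-dimethoxyphenylacetyl chloride) to give the triaryl ketone F8, in which C10 is labile. RuCl[(R,R)-TsDPEN](mesitylene) with HCO2H/Et3N would reduce F8 with dynamic kinetic resolution to the (10R,11R)-carbinol F9. HCl/MeOH followed by catalytic TsOH in CH2Cl2 would remove the acetal and close the trans ring to 36.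

**Step 19.** Cleavage of eight ethers may stop short. The strong Lewis acid may also open the O–C9 and O–C11 bonds irreversibly through loss of H8 or H10 from the benzylic cations, or oxidise the emerging polyphenol during work-up.

The fallback sets out from 36 and returns at 37, and makes no new compound (entry F0). NaSEt in DMF at 140 °C would remove the methyl groups by nucleophilic attack at methyl under basic, non-ionising conditions, so that no benzylic cation can form; acidification under argon would then give 37.

## Further compounds

F1 | step 8 | methyl 4-bromo-1-(3,5-dimethoxyphenyl)-5,7-bis(methoxymethoxy)-2-oxo-2,3-dihydro-1H-indene-1-carboxylate | COC(=O)C1(c2cc(OC)cc(OC)c2)C(=O)Cc2c(Br)c(OCOC)cc(OCOC)c21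
F2 | step 8 | methyl 2-{2-bromo-6-[1-(3,5-dimethoxyphenyl)-2-methoxy-2-oxoethyl]-3,5-bis(methoxymethoxy)phenyl}acetate | COC(=O)C(c1cc(OC)cc(OC)c1)c1c(OCOC)cc(OCOC)c(Br)c1CC(=O)OC
F3 | step 8 | 2-{2-bromo-6-[1-(3,5-dimethoxyphenyl)-2-methoxy-2-oxoethyl]-3,5-bis(methoxymethoxy)phenyl}acetic acid | COC(=O)C(c1cc(OC)cc(OC)c1)c1c(OCOC)cc(OCOC)c(Br)c1CC(=O)O
F4 | step 13 | (9S)-[(8S)-1-bromo-7,9-dimethoxy-2,4-bis(methoxymethoxy)-5H-dibenzo[a,d]cyclohepten-5-yl](4-methoxyphenyl)methanol | COCOc1cc(OCOC)c2c(c1Br)C=Cc1c(OC)cc(OC)cc1[C@@H]2[C@H](O)c1ccc(OC)cc1
F5 | step 15 | (8R,9R)-7-methoxy-6,7-dihydro derivative of 25 (both C7 epimers) | Oc1cc2c3c(c1Br)CC(OC)c1c(OC)cc(OC)cc1[C@H]3[C@H](c1ccc(OC)cc1)O2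
F6 | step 18 | (7R,8R,9R)-methoxymethyl ether of 27 | COCOc1cc2c3c(c1Br)C[C@H](c1ccc(OC)cc1OC)c1c(OC)cc(OC)cc1[C@H]3[C@H](c1ccc(OC)cc1)O2
F7 | step 18 | 2-(3,5-dimethoxyphenyl)-1-(4-methoxyphenyl)ethanone | COc1ccc(cc1)C(=O)Cc1cc(OC)cc(OC)c1
F8 | step 18 | (7R,8R,9R)-triaryl ketone (as F6 with Br replaced by CH(3,5-dimethoxyphenyl)C(=O)(4-methoxyphenyl); C10 labile) | COCOc1cc2c3c(c1C(C(=O)c1ccc(OC)cc1)c1cc(OC)cc(OC)c1)C[C@H](c1ccc(OC)cc1OC)c1c(OC)cc(OC)cc1[C@H]3[C@H](c1ccc(OC)cc1)O2
F9 | step 18 | (7R,8R,9R,10R,11R)-carbinol from F8 | COCOc1cc2c3c(c1[C@H]([C@@H](O)c1ccc(OC)cc1)c1cc(OC)cc(OC)c1)C[C@H](c1ccc(OC)cc1OC)c1c(OC)cc(OC)cc1[C@H]3[C@H](c1ccc(OC)cc1)O2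
F0 | step 19 | none | none
A1 | alternative 1 | acyclic triyne (7S,8R,9R,10R,11R) with alkoxy-1,3-diyne, tethered alkyne, C11 carbinol and C7 silyl ether | COc1ccc(cc1)[C@H](O)[C@H](c1cc(OC)cc(OC)c1)C#CC#CO[C@@H](c1ccc(OC)cc1)[C@H](c1cc(OC)cc(OC)c1)C#CC[C@H](O[Si](C)(C)C(C)(C)C)c1ccc(OC)cc1OC
A2 | alternative 1 | benzodifuran core with silyloxy diarylethyl arm on ring A | COc1ccc([C@@H]2Oc3cc4c(c(c3[C@H]2c2cc(OC)cc(OC)c2)C[C@H](O[Si](C)(C)C(C)(C)C)c2ccc(OC)cc2OC)[C@@H](c2cc(OC)cc(OC)c2)[C@H](c2ccc(OC)cc2)O4)cc1
A3 | alternative 2 | ring A-fused cycloheptenyl diazomethyl ketone with dihydrobenzofuran 2 | C(Oc1cc2c3c(c1)C[C@H](c1ccc(OC)cc1OC)C=C([C@H]3[C@H](c1ccc(OC)cc1)O2)C(=O)C=[N+]=[N-])c1ccccc1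
A4 | alternative 2 | triisopropylsiloxyethyne | C#CO[Si](C(C)C)(C(C)C)C(C)C
A5 | alternative 2 | ring B phenol silyl ether of the dibenzocycloheptane–dihydrobenzofuran core | C(Oc1cc2c3c(c1)C[C@H](c1ccc(OC)cc1OC)c1c(O)cc(O[Si](C(C)C)(C(C)C)C(C)C)cc1[C@H]3[C@H](c1ccc(OC)cc1)O2)c1ccccc1
A6 | alternative 3 | (2R)-7-(benzyloxy)-2-(4-methoxyphenyl)-5-methylchroman-4-one | O=C1C[C@H](c2ccc(OC)cc2)Oc2cc(OCc3ccccc3)cc(C)c21
A7 | alternative 3 | methyl (2R,3R)-6-(benzyloxy)-2-(4-methoxyphenyl)-4-methyl-2,3-dihydrobenzofuran-3-carboxylate | COC(=O)[C@H]1[C@H](c2ccc(OC)cc2)Oc2cc(OCc3ccccc3)cc(C)c21
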